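To name the leader at the end of each flask, count turnovers of the charge.

    starting material + starting material ⇌ product (K1 = 8.3 /M, k1 = 1.75 × 10⁻⁵ /M/s)

| flask | starting material | time |
|---|---|---|
| violet | 1.5 M | 4.0 h |
| grey | 1.5 M | 8.0 h |

- which of these there is most of at the end, counted by the starting material in it, violet (product / starting material)
- which of these there is most of at the end, counted by the starting material in it, grey (product / starting material)
- amount of the one of these that there is most of at the end, in percent of the starting material charged, violet
- amount of the one of these that there is most of at the end, in percent of the starting material charged, grey

- in percentages every species weighs as the starting material in it: one product counts as two
- a step written with two of one species runs at k times the square of its concentration and takes two of it each time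
- run time (violet): 4.0 h

Let a be the fraction of the charge still present as starting material; the remainder, 1 − a, stands as product.

First, the forward step alone. With k its rate constant and c the charge, the square in the rate gives

a = 1 / (1 + t/τ), with τ = 1 / (2·k·c) = 5.29 h

This τ is the turnover time, the time in which the forward step by itself halves the charge (its second-order half-life).

Violet, at 4.0 h, has t/τ = 0.756, below 1, so a = 0.569.

Grey, at 8.0 h, has t/τ = 1.51, above 1, so a = 0.398.

Next, the back step. Its pace against the forward pace is

(1 − a) / (2·K·c·a·a)

With the figures above, this comes to 0.0533 at the end of violet and 0.153 at the end of grey, and it is smaller earlier. So both values of a are lower limits, and grey's is the looser one.

Last, the rest: the flask holds no further step, and the two steps balance at a = 0.181, below grey's figure. This reckoning therefore commits to starting material leading in violet and product in grey, each with a slightly above its limit.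

The forecast, from “Second-order forward, first-order reverse”, names starting material at 57.5% for violet and product at 58.8% for grey. That leaves 41.2% of the charge as starting material in grey, just above the limit of 39.8% reckoned here.

The simulation gives starting material at 57.5% in violet and product at 58.8% in grey.

The difference in time is the main reason that grey holds 41.2% starting material where violet holds 57.5%: 1.51 turnovers against 0.756. The same count serves the grey flask left until 20 h, which has run 3.78 turnovers, so the forward step alone leaves a = 0.209. That neighbour holds 25.0% starting material, 4.1 percentage points above the count.

Its constants belong to no real substance; what happens was integrated by code.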